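**Retrosynthetic overview**
- Last bond: the ester C–O between the lactone C5 hydroxyl and a bis-silylated dienoic acid (Yamaguchi esterification), then desilylation.
- The δ-lactone is the only ring: it is closed by ring-closing metathesis of an acrylate, followed by conjugate reduction. The C5/C6 oxygen stereocentres come from a (Z)-γ-alkoxyallylboration of an α-methyl aldehyde.
- That aldehyde: the C2 methyl is set by ruthenium-catalysed asymmetric hydrogenation of an enoic acid; the C4 methyl (first stereocentre) by lipase desymmetrisation of a malonate-derived prochiral diacetate.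
- The dienoic acid: Wittig then Horner–Wadsworth–Emmons chain extension of an aldehyde whose single stereocentre comes from a second lipase desymmetrisation.

Abbreviations: TBS = tert-butyldimethylsilyl, PMB = 4-methoxybenzyl, Ts = 4-methylbenzenesulfonyl, Ipc = isopinocampheyl, DMP = Dess–Martin periodinane.

Assumption: the lipase is taken to hydrolyse the pro-R acetoxymethyl arm of both prochiral diacetates (by analogy with the empirical size rule for primary alcohols with Burkholderia cepacia lipase); this sense has to be confirmed by Mosher ester analysis of the two monoacetates.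

**Fragment A: lactone alcohol**

Step 1
Reactants: 1 ethyl (2E)-2-methylbut-2-enoate (ethyl tiglate)
Product: 2 (2E)-2-methylbut-2-en-1-ol
Conditions: i-Bu2AlH (2.2 equiv), CH2Cl2, −78 → 0 °C
Reagents that add atoms: none
Why: Ester reduction by a dialkylaluminium hydride is a clean 1,2-reduction that gives the allylic alcohol and leaves the E alkene untouched.

Step 2
Reactants: 2 (2E)-2-methylbut-2-en-1-ol
Product: 3 (2E)-1-bromo-2-methylbut-2-ene
Conditions: PBr3 (0.4 equiv), Et2O, −10 → 0 °C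
Reagents that add atoms: phosphorus tribromide, BrP(Br)Br
Why: Alcohol-to-bromide substitution (SN2 on the phosphite ester) at the primary allylic carbon keeps the alkene geometry.

Step 3
Reactants: 3 (2E)-1-bromo-2-methylbut-2-ene; 4 diethyl propanedioate (diethyl malonate)
Product: 5 diethyl 2-[(2E)-2-methylbut-2-en-1-yl]propanedioate
Conditions: NaH (1.0 equiv), 4 (2 equiv), THF, 0 °C → rt
Reagents that add atoms: none
Why: Malonic ester alkylation, in which the soft sodium malonate displaces the primary allylic bromide by SN2 and excess malonate suppresses dialkylation.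

Step 4
Reactants: 5 diethyl 2-[(2E)-2-methylbut-2-en-1-yl]propanedioate
Product: 6 2-[(2E)-2-methylbut-2-en-1-yl]propane-1,3-diol
Conditions: LiAlH4, THF, 0 °C → reflux
Reagents that add atoms: none
Why: Hydride reduction of both esters gives the prochiral 2-substituted propane-1,3-diol, the isolated alkene being inert.

Step 5
Reactants: 6 2-[(2E)-2-methylbut-2-en-1-yl]propane-1,3-diol
Product: 7 2-[(2E)-2-methylbut-2-en-1-yl]propane-1,3-diyl diacetate
Conditions: Ac2O, pyridine, DMAP (cat.), CH2Cl2, rt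
Reagents that add atoms: acetic anhydride, CC(=O)OC(C)=O
Why: Exhaustive O-acetylation (DMAP nucleophilic catalysis) gives the prochiral diacetate that the enzyme accepts.

Step 6
Reactants: 7 2-[(2E)-2-methylbut-2-en-1-yl]propane-1,3-diyl diacetate
Product: 8 (2S,4E)-2-(hydroxymethyl)-4-methylhex-4-en-1-yl acetate
Conditions: lipase from Burkholderia cepacia (immobilised), 0.1 M NaH2PO4/Na2HPO4 buffer pH 7.0/acetone 9:1, 25 °C, stopped when one acetate is cleaved
Reagents that add atoms: none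
Why: Enzymatic desymmetrisation (enantiotopic-group-selective ester hydrolysis by a lipase, a serine hydrolase) cleaves only the pro-R acetoxymethyl arm and so sets the first stereocentre by asymmetric catalysis, with over-hydrolysis of the minor enantiomer raising the ee.

Step 7
Reactants: 8 (2S,4E)-2-(hydroxymethyl)-4-methylhex-4-en-1-yl acetate
Product: 9 (2R,4E)-4-methyl-2-{[(4-methylbenzenesulfonyl)oxy]methyl}hex-4-en-1-yl acetate
Conditions: TsCl, pyridine, 0 °C
Reagents that add atoms: 4-methylbenzenesulfonyl chloride, Cc1ccc(cc1)S(=O)(=O)Cl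
Why: Sulfonylation of the free primary alcohol in a weak base at 0 °C is faster than the acetyl migration that would racemise 8.

Step 8
Reactants: 9 (2R,4E)-4-methyl-2-{[(4-methylbenzenesulfonyl)oxy]methyl}hex-4-en-1-yl acetate
Product: 10 (2R,4E)-2,4-dimethylhex-4-en-1-ol
Conditions: LiBHEt3 (4 equiv), THF, 0 °C → rt
Reagents that add atoms: none
Why: Hydride SN2 displacement of the primary tosylate turns that arm into the methyl group while the same reagent reductively cleaves the acetate, so the stereocentre from step 6 is carried over unchanged.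

Step 9
Reactants: 10 (2R,4E)-2,4-dimethylhex-4-en-1-ol
Product: 11 (2R,4E)-2,4-dimethylhex-4-enal
Conditions: DMP, CH2Cl2, 0 °C → rt; crude aldehyde used at once
Reagents that add atoms: none
Why: Dess–Martin oxidation stops at the aldehyde under near-neutral conditions that do not epimerise the α-stereocentre.

Step 10
Reactants: 11 (2R,4E)-2,4-dimethylhex-4-enal
Product: 12 ethyl (2E,4R,6E)-2,4,6-trimethylocta-2,6-dienoate
Conditions: Ph3P=C(CH3)CO2Et, CH2Cl2, rt → 40 °C
Reagents that add atoms: ethyl 2-(triphenyl-λ5-phosphanylidene)propanoate, CCOC(=O)C(C)=P(c1ccccc1)(c1ccccc1)c1ccccc1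
Why: Wittig olefination with a stabilised ylide gives the E-trisubstituted enoate without a base that could epimerise C4.

Step 11
Reactants: 12 ethyl (2E,4R,6E)-2,4,6-trimethylocta-2,6-dienoate
Product: 13 (2E,4R,6E)-2,4,6-trimethylocta-2,6-dienoic acid
Conditions: LiOH·H2O, THF/MeOH/H2O, 50 °C; then 1 M HCl to pH 3
Reagents that add atoms: lithium hydroxide, [Li+].[OH-]
Why: Ester saponification frees the carboxylic acid that the hydrogenation catalyst needs as its coordinating group.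

Step 12
Reactants: 13 (2E,4R,6E)-2,4,6-trimethylocta-2,6-dienoic acid
Product: 14 (2S,4S,6E)-2,4,6-trimethyloct-6-enoic acid
Conditions: H2 (4 atm), Ru(OAc)2[(S)-H8-BINAP] (1 mol%; H8-BINAP = 2,2'-bis(diphenylphosphino)-5,5',6,6',7,7',8,8'-octahydro-1,1'-binaphthyl), MeOH, 20 °C
Reagents that add atoms: none
Why: Carboxylate-directed Noyori-type asymmetric hydrogenation with the divalent ruthenium (S)-ligand complex adds H2 to one face of the tiglic-acid-type alkene and sets C2 as S under catalyst control, while the non-coordinating trisubstituted alkene is not reduced.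

Step 13
Reactants: 14 (2S,4S,6E)-2,4,6-trimethyloct-6-enoic acid
Product: 15 (2S,4S,6E)-2,4,6-trimethyloct-6-en-1-ol
Conditions: LiAlH4, THF, 0 °C → rt
Reagents that add atoms: none
Why: Hydride reduction of the acid to the primary alcohol touches neither stereocentre nor the alkene.

Step 14
Reactants: 15 (2S,4S,6E)-2,4,6-trimethyloct-6-en-1-ol
Product: 16 (2S,4S,6E)-2,4,6-trimethyloct-6-enal
Conditions: DMP, CH2Cl2, 0 °C → rt; used at once
Reagents that add atoms: none
Why: Dess–Martin oxidation gives the α-methyl aldehyde without epimerisation or over-oxidation.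

Step 15
Reactants: 16 (2S,4S,6E)-2,4,6-trimethyloct-6-enal
Product: 18 (3R,4R,5S,7S,9E)-3-[(4-methoxyphenyl)methoxy]-5,7,9-trimethylundeca-1,9-dien-4-ol, via diisopinocampheylborinate ester 17 (not isolated)
Conditions: allyl PMB ether, s-BuLi, THF, −78 °C; (−)-Ipc2BOMe; BF3·OEt2; then 16, −78 °C; NaOH, H2O2, 0 °C → rt
Reagents that add atoms: allyl 4-methoxybenzyl ether, C=CCOCc1ccc(OC)cc1
Why: Brown asymmetric (Z)-γ-alkoxyallylboration proceeds through a chair Zimmerman–Traxler transition state in which the Z reagent gives the 3,4-syn relationship and the (+)-α-pinene-derived Ipc ligands select the aldehyde face that gives 4R (hence 3R), overriding the weak bias of the α-methyl centre.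

Step 16
Reactants: 18 (3R,4R,5S,7S,9E)-3-[(4-methoxyphenyl)methoxy]-5,7,9-trimethylundeca-1,9-dien-4-ol
Product: 19 (3R,4R,5S,7S,9E)-3-[(4-methoxyphenyl)methoxy]-5,7,9-trimethylundeca-1,9-dien-4-yl prop-2-enoate
Conditions: acryloyl chloride, i-Pr2NEt, DMAP (cat.), CH2Cl2, 0 °C → rt
Reagents that add atoms: acryloyl chloride, C=CC(=O)Cl
Why: O-acylation of the secondary alcohol by the acid chloride installs the acrylate partner for ring closure.

Step 17
Reactants: 19 (3R,4R,5S,7S,9E)-3-[(4-methoxyphenyl)methoxy]-5,7,9-trimethylundeca-1,9-dien-4-yl prop-2-enoate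
Product: 20 (5R,6R)-6-[(2S,4S,6E)-4,6-dimethyloct-6-en-2-yl]-5-[(4-methoxyphenyl)methoxy]-5,6-dihydro-2H-pyran-2-one
Conditions: second-generation Grubbs catalyst RuCl2(=CHPh)(PCy3)(H2IMes) (5 mol%), CH2Cl2 (5 mM), 40 °C
Reagents that add atoms: none
Why: Ring-closing metathesis between the acrylate and the terminal vinyl group closes the six-membered unsaturated lactone with loss of ethene, the hindered trisubstituted alkene staying out of the reaction.

Step 18
Reactants: 20 (5R,6R)-6-[(2S,4S,6E)-4,6-dimethyloct-6-en-2-yl]-5-[(4-methoxyphenyl)methoxy]-5,6-dihydro-2H-pyran-2-one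
Product: 21 (5R,6R)-6-[(2S,4S,6E)-4,6-dimethyloct-6-en-2-yl]-5-[(4-methoxyphenyl)methoxy]oxan-2-one
Conditions: [(Ph3P)CuH]6 (0.5 equiv), H2O (5 equiv), degassed toluene, rt
Reagents that add atoms: none
Why: Conjugate (1,4-) hydride reduction by the monovalent copper hydride is specific for the α,β-unsaturated lactone and leaves the isolated trisubstituted alkene and the PMB ether alone.

Step 19
Reactants: 21 (5R,6R)-6-[(2S,4S,6E)-4,6-dimethyloct-6-en-2-yl]-5-[(4-methoxyphenyl)methoxy]oxan-2-one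
Product: 22 (5R,6R)-6-[(2S,4S,6E)-4,6-dimethyloct-6-en-2-yl]-5-hydroxyoxan-2-one
Conditions: DDQ (1.3 equiv), CH2Cl2/NaH2PO4–Na2HPO4 buffer pH 7 (10:1), 0 °C; used at once in step 32
Reagents that add atoms: none
Why: Oxidative PMB ether cleavage by DDQ (hydride abstraction, then hydrolysis of the oxocarbenium ion) frees the C5 hydroxyl under buffered neutral conditions that avoid acid- or base-promoted translactonisation.

**Fragment B: dienoic acid**

Step 20
Reactants: 4 diethyl propanedioate; 23 (2-bromoethoxy)(tert-butyl)dimethylsilane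
Product: 24 diethyl 2-{2-[(tert-butyldimethylsilyl)oxy]ethyl}propanedioate
Conditions: NaH, NaI (cat.), 4 (2 equiv), THF/DMF, 0 → 60 °C
Reagents that add atoms: none
Why: Malonic ester alkylation (SN2, iodide catalysis) joins the silyloxyethyl arm to the future stereocentre.

Step 21
Reactants: 24 diethyl 2-{2-[(tert-butyldimethylsilyl)oxy]ethyl}propanedioate
Product: 25 2-{2-[(tert-butyldimethylsilyl)oxy]ethyl}propane-1,3-diol
Conditions: LiAlH4, THF, 0 °C
Reagents that add atoms: none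
Why: Hydride reduction of both esters gives the prochiral diol, the primary TBS ether being stable to LiAlH4 at 0 °C.

Step 22
Reactants: 25 2-{2-[(tert-butyldimethylsilyl)oxy]ethyl}propane-1,3-diol
Product: 26 2-{2-[(tert-butyldimethylsilyl)oxy]ethyl}propane-1,3-diyl diacetate
Conditions: Ac2O, pyridine, DMAP (cat.), CH2Cl2, rt
Reagents that add atoms: acetic anhydride, CC(=O)OC(C)=O
Why: Exhaustive O-acetylation gives the prochiral diacetate for the enzyme.

Step 23
Reactants: 26 2-{2-[(tert-butyldimethylsilyl)oxy]ethyl}propane-1,3-diyl diacetate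
Product: 27 (2S)-4-[(tert-butyldimethylsilyl)oxy]-2-(hydroxymethyl)butyl acetate
Conditions: lipase from Burkholderia cepacia (immobilised), 0.1 M NaH2PO4/Na2HPO4 buffer pH 7.0/acetone 9:1, 25 °C, stopped when one acetate is cleaved
Reagents that add atoms: none
Why: Enzymatic desymmetrisation (enantiotopic-group-selective ester hydrolysis by a lipase) cleaves the pro-R acetoxymethyl arm and sets the only stereocentre of this fragment by asymmetric catalysis.

Step 24
Reactants: 27 (2S)-4-[(tert-butyldimethylsilyl)oxy]-2-(hydroxymethyl)butyl acetate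
Product: 28 (2R)-4-[(tert-butyldimethylsilyl)oxy]-2-{[(tert-butyldimethylsilyl)oxy]methyl}butyl acetate
Conditions: TBSCl, imidazole, DMF, 0 °C
Reagents that add atoms: tert-butyldimethylsilyl chloride, CC(C)(C)[Si](C)(C)Cl
Why: Silylation of the free primary alcohol (imidazole-catalysed silyl transfer) fixes the differentiation of the two arms before acetyl migration can occur.

Step 25
Reactants: 28 (2R)-4-[(tert-butyldimethylsilyl)oxy]-2-{[(tert-butyldimethylsilyl)oxy]methyl}butyl acetate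
Product: 29 (2R)-4-[(tert-butyldimethylsilyl)oxy]-2-{[(tert-butyldimethylsilyl)oxy]methyl}butan-1-ol
Conditions: i-Bu2AlH (2.2 equiv), CH2Cl2, −78 °C
Reagents that add atoms: none
Why: Reductive cleavage of the acetate at −78 °C avoids the basic conditions under which 1,3-silyl migration would racemise the product.

Step 26
Reactants: 29 (2R)-4-[(tert-butyldimethylsilyl)oxy]-2-{[(tert-butyldimethylsilyl)oxy]methyl}butan-1-ol
Product: 30 (2S)-4-[(tert-butyldimethylsilyl)oxy]-2-{[(tert-butyldimethylsilyl)oxy]methyl}butanal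
Conditions: DMP, CH2Cl2, 0 °C → rt; used at once
Reagents that add atoms: none
Why: Dess–Martin oxidation gives the α-branched β-silyloxy aldehyde without epimerisation or β-elimination.

Step 27
Reactants: 30 (2S)-4-[(tert-butyldimethylsilyl)oxy]-2-{[(tert-butyldimethylsilyl)oxy]methyl}butanal
Product: 31 ethyl (2E,4R)-6-[(tert-butyldimethylsilyl)oxy]-4-{[(tert-butyldimethylsilyl)oxy]methyl}-2-methylhex-2-enoate
Conditions: Ph3P=C(CH3)CO2Et, CH2Cl2, rt → 40 °C
Reagents that add atoms: ethyl 2-(triphenyl-λ5-phosphanylidene)propanoate, CCOC(=O)C(C)=P(c1ccccc1)(c1ccccc1)c1ccccc1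
Why: Wittig olefination with a stabilised ylide gives the E-trisubstituted enoate under base-free conditions that keep the allylic stereocentre intact.

Step 28
Reactants: 31 ethyl (2E,4R)-6-[(tert-butyldimethylsilyl)oxy]-4-{[(tert-butyldimethylsilyl)oxy]methyl}-2-methylhex-2-enoate
Product: 32 (2E,4R)-6-[(tert-butyldimethylsilyl)oxy]-4-{[(tert-butyldimethylsilyl)oxy]methyl}-2-methylhex-2-en-1-ol
Conditions: i-Bu2AlH (2.2 equiv), CH2Cl2, −78 °C
Reagents that add atoms: none
Why: 1,2-Reduction of the enoate by the aluminium hydride gives the allylic alcohol without conjugate reduction.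

Step 29
Reactants: 32 (2E,4R)-6-[(tert-butyldimethylsilyl)oxy]-4-{[(tert-butyldimethylsilyl)oxy]methyl}-2-methylhex-2-en-1-ol
Product: 33 (2E,4R)-6-[(tert-butyldimethylsilyl)oxy]-4-{[(tert-butyldimethylsilyl)oxy]methyl}-2-methylhex-2-enal
Conditions: MnO2 (excess), CH2Cl2, rt
Reagents that add atoms: none
Why: Allylic oxidation by MnO2 is selective for the allylic alcohol and gives the E-enal without isomerisation.

Step 30
Reactants: 33 (2E,4R)-6-[(tert-butyldimethylsilyl)oxy]-4-{[(tert-butyldimethylsilyl)oxy]methyl}-2-methylhex-2-enal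
Product: 34 ethyl (2E,4E,6R)-8-[(tert-butyldimethylsilyl)oxy]-6-{[(tert-butyldimethylsilyl)oxy]methyl}-4-methylocta-2,4-dienoate
Conditions: (EtO)2P(O)CH2CO2Et, NaH, THF, 0 °C → rt (anion pre-formed)
Reagents that add atoms: triethyl phosphonoacetate, CCOC(=O)CP(=O)(OCC)OCC
Why: Horner–Wadsworth–Emmons olefination with a stabilised phosphonate anion gives the new disubstituted alkene E-selectively and completes the (2E,4E)-dienoate.

Step 31
Reactants: 34 ethyl (2E,4E,6R)-8-[(tert-butyldimethylsilyl)oxy]-6-{[(tert-butyldimethylsilyl)oxy]methyl}-4-methylocta-2,4-dienoate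
Product: 35 (2E,4E,6R)-8-[(tert-butyldimethylsilyl)oxy]-6-{[(tert-butyldimethylsilyl)oxy]methyl}-4-methylocta-2,4-dienoic acid
Conditions: LiOH·H2O, THF/MeOH/H2O, rt; then cold 0.5 M HCl to pH 4
Reagents that add atoms: lithium hydroxide, [Li+].[OH-]
Why: Ester saponification gives the free dienoic acid while the primary TBS ethers survive aqueous hydroxide at room temperature.

**Coupling and deprotection**

Step 32
Reactants: 35 (2E,4E,6R)-8-[(tert-butyldimethylsilyl)oxy]-6-{[(tert-butyldimethylsilyl)oxy]methyl}-4-methylocta-2,4-dienoic acid; 22 (5R,6R)-6-[(2S,4S,6E)-4,6-dimethyloct-6-en-2-yl]-5-hydroxyoxan-2-one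
Product: 37 (2R,3R)-2-[(2S,4S,6E)-4,6-dimethyloct-6-en-2-yl]-6-oxooxan-3-yl (2E,4E,6R)-8-[(tert-butyldimethylsilyl)oxy]-6-{[(tert-butyldimethylsilyl)oxy]methyl}-4-methylocta-2,4-dienoate, via trichlorobenzoyl mixed anhydride 36 (not isolated)
Conditions: 2,4,6-trichlorobenzoyl chloride, Et3N, toluene, rt; then 22, DMAP, toluene, 0 °C → rt
Reagents that add atoms: none
Why: Yamaguchi esterification acylates the hindered secondary alcohol through the mixed anhydride and the acylpyridinium ion, with retention at C5 and fast enough to outrun translactonisation of 22.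

Step 33
Reactants: 37 (2R,3R)-2-[(2S,4S,6E)-4,6-dimethyloct-6-en-2-yl]-6-oxooxan-3-yl (2E,4E,6R)-8-[(tert-butyldimethylsilyl)oxy]-6-{[(tert-butyldimethylsilyl)oxy]methyl}-4-methylocta-2,4-dienoate
Product: 38 (2R,3R)-2-[(2S,4S,6E)-4,6-dimethyloct-6-en-2-yl]-6-oxooxan-3-yl (2E,4E,6R)-8-hydroxy-6-(hydroxymethyl)-4-methylocta-2,4-dienoate (target)
Conditions: HF·pyridine, pyridine, THF, 0 °C → rt
Reagents that add atoms: none
Why: Fluoride-mediated desilylation under buffered, weakly acidic conditions removes both primary TBS ethers without opening the lactone or cleaving the dienoate ester.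

**Compound list**

1 | ethyl (2E)-2-methylbut-2-enoate | C/C=C(\C)C(=O)OCC | starting material
2 | (2E)-2-methylbut-2-en-1-ol | C/C=C(\C)CO | intermediate
3 | (2E)-1-bromo-2-methylbut-2-ene | C/C=C(\C)CBr | intermediate
4 | diethyl propanedioate | CCOC(=O)CC(=O)OCC | starting material
5 | diethyl 2-[(2E)-2-methylbut-2-en-1-yl]propanedioate | C/C=C(\C)CC(C(=O)OCC)C(=O)OCC | intermediate
6 | 2-[(2E)-2-methylbut-2-en-1-yl]propane-1,3-diol | C/C=C(\C)CC(CO)CO | intermediate
7 | 2-[(2E)-2-methylbut-2-en-1-yl]propane-1,3-diyl diacetate | C/C=C(\C)CC(COC(C)=O)COC(C)=O | intermediate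
8 | (2S,4E)-2-(hydroxymethyl)-4-methylhex-4-en-1-yl acetate | C/C=C(\C)C[C@@H](CO)COC(C)=O | intermediate
9 | (2R,4E)-4-methyl-2-{[(4-methylbenzenesulfonyl)oxy]methyl}hex-4-en-1-yl acetate | C/C=C(\C)C[C@@H](COS(=O)(=O)c1ccc(C)cc1)COC(C)=O | intermediate
10 | (2R,4E)-2,4-dimethylhex-4-en-1-ol | C/C=C(\C)C[C@@H](C)CO | intermediate
11 | (2R,4E)-2,4-dimethylhex-4-enal | C/C=C(\C)C[C@@H](C)C=O | intermediate
12 | ethyl (2E,4R,6E)-2,4,6-trimethylocta-2,6-dienoate | C/C=C(\C)C[C@@H](C)/C=C(\C)C(=O)OCC | intermediate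
13 | (2E,4R,6E)-2,4,6-trimethylocta-2,6-dienoic acid | C/C=C(\C)C[C@@H](C)/C=C(\C)C(=O)O | intermediate
14 | (2S,4S,6E)-2,4,6-trimethyloct-6-enoic acid | C/C=C(\C)C[C@@H](C)C[C@H](C)C(=O)O | intermediate
15 | (2S,4S,6E)-2,4,6-trimethyloct-6-en-1-ol | C/C=C(\C)C[C@@H](C)C[C@H](C)CO | intermediate
16 | (2S,4S,6E)-2,4,6-trimethyloct-6-enal | C/C=C(\C)C[C@@H](C)C[C@H](C)C=O | intermediate
17 | (3R,4R,5S,7S,9E)-3-[(4-methoxyphenyl)methoxy]-5,7,9-trimethylundeca-1,9-dien-4-yl bis[(1R,2S,3R,5R)-isopinocampheyl]borinate | C/C=C(\C)C[C@@H](C)C[C@H](C)[C@@H](OB([C@@H]1C[C@@H]2C[C@H]([C@H]1C)C2(C)C)[C@@H]1C[C@@H]2C[C@H]([C@H]1C)C2(C)C)[C@@H](C=C)OCc1ccc(OC)cc1 | intermediate (not isolated)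
18 | (3R,4R,5S,7S,9E)-3-[(4-methoxyphenyl)methoxy]-5,7,9-trimethylundeca-1,9-dien-4-ol | C/C=C(\C)C[C@@H](C)C[C@H](C)[C@@H](O)[C@@H](C=C)OCc1ccc(OC)cc1 | intermediate
19 | (3R,4R,5S,7S,9E)-3-[(4-methoxyphenyl)methoxy]-5,7,9-trimethylundeca-1,9-dien-4-yl prop-2-enoate | C/C=C(\C)C[C@@H](C)C[C@H](C)[C@@H](OC(=O)C=C)[C@@H](C=C)OCc1ccc(OC)cc1 | intermediate
20 | (5R,6R)-6-[(2S,4S,6E)-4,6-dimethyloct-6-en-2-yl]-5-[(4-methoxyphenyl)methoxy]-5,6-dihydro-2H-pyran-2-one | C/C=C(\C)C[C@@H](C)C[C@H](C)[C@H]1OC(=O)C=C[C@H]1OCc1ccc(OC)cc1 | intermediate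
21 | (5R,6R)-6-[(2S,4S,6E)-4,6-dimethyloct-6-en-2-yl]-5-[(4-methoxyphenyl)methoxy]oxan-2-one | C/C=C(\C)C[C@@H](C)C[C@H](C)[C@H]1OC(=O)CC[C@H]1OCc1ccc(OC)cc1 | intermediate
22 | (5R,6R)-6-[(2S,4S,6E)-4,6-dimethyloct-6-en-2-yl]-5-hydroxyoxan-2-one | C/C=C(\C)C[C@@H](C)C[C@H](C)[C@H]1OC(=O)CC[C@H]1O | intermediate
23 | (2-bromoethoxy)(tert-butyl)dimethylsilane | BrCCO[Si](C)(C)C(C)(C)C | starting material
24 | diethyl 2-{2-[(tert-butyldimethylsilyl)oxy]ethyl}propanedioate | CCOC(=O)C(CCO[Si](C)(C)C(C)(C)C)C(=O)OCC | intermediate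
25 | 2-{2-[(tert-butyldimethylsilyl)oxy]ethyl}propane-1,3-diol | OCC(CO)CCO[Si](C)(C)C(C)(C)C | intermediate
26 | 2-{2-[(tert-butyldimethylsilyl)oxy]ethyl}propane-1,3-diyl diacetate | CC(=O)OCC(COC(C)=O)CCO[Si](C)(C)C(C)(C)C | intermediate
27 | (2S)-4-[(tert-butyldimethylsilyl)oxy]-2-(hydroxymethyl)butyl acetate | CC(=O)OC[C@H](CO)CCO[Si](C)(C)C(C)(C)C | intermediate
28 | (2R)-4-[(tert-butyldimethylsilyl)oxy]-2-{[(tert-butyldimethylsilyl)oxy]methyl}butyl acetate | CC(=O)OC[C@H](CO[Si](C)(C)C(C)(C)C)CCO[Si](C)(C)C(C)(C)C | intermediate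
29 | (2R)-4-[(tert-butyldimethylsilyl)oxy]-2-{[(tert-butyldimethylsilyl)oxy]methyl}butan-1-ol | OC[C@H](CO[Si](C)(C)C(C)(C)C)CCO[Si](C)(C)C(C)(C)C | intermediate
30 | (2S)-4-[(tert-butyldimethylsilyl)oxy]-2-{[(tert-butyldimethylsilyl)oxy]methyl}butanal | O=C[C@H](CO[Si](C)(C)C(C)(C)C)CCO[Si](C)(C)C(C)(C)C | intermediate
31 | ethyl (2E,4R)-6-[(tert-butyldimethylsilyl)oxy]-4-{[(tert-butyldimethylsilyl)oxy]methyl}-2-methylhex-2-enoate | CCOC(=O)/C(C)=C/[C@H](CO[Si](C)(C)C(C)(C)C)CCO[Si](C)(C)C(C)(C)C | intermediate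
32 | (2E,4R)-6-[(tert-butyldimethylsilyl)oxy]-4-{[(tert-butyldimethylsilyl)oxy]methyl}-2-methylhex-2-en-1-ol | OC/C(C)=C/[C@H](CO[Si](C)(C)C(C)(C)C)CCO[Si](C)(C)C(C)(C)C | intermediate
33 | (2E,4R)-6-[(tert-butyldimethylsilyl)oxy]-4-{[(tert-butyldimethylsilyl)oxy]methyl}-2-methylhex-2-enal | O=C/C(C)=C/[C@H](CO[Si](C)(C)C(C)(C)C)CCO[Si](C)(C)C(C)(C)C | intermediate
34 | ethyl (2E,4E,6R)-8-[(tert-butyldimethylsilyl)oxy]-6-{[(tert-butyldimethylsilyl)oxy]methyl}-4-methylocta-2,4-dienoate | CCOC(=O)/C=C/C(C)=C/[C@H](CO[Si](C)(C)C(C)(C)C)CCO[Si](C)(C)C(C)(C)C | intermediate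
35 | (2E,4E,6R)-8-[(tert-butyldimethylsilyl)oxy]-6-{[(tert-butyldimethylsilyl)oxy]methyl}-4-methylocta-2,4-dienoic acid | OC(=O)/C=C/C(C)=C/[C@H](CO[Si](C)(C)C(C)(C)C)CCO[Si](C)(C)C(C)(C)C | intermediate
36 | (2E,4E,6R)-8-[(tert-butyldimethylsilyl)oxy]-6-{[(tert-butyldimethylsilyl)oxy]methyl}-4-methylocta-2,4-dienoic 2,4,6-trichlorobenzoic anhydride | O=C(OC(=O)c1c(Cl)cc(Cl)cc1Cl)/C=C/C(C)=C/[C@H](CO[Si](C)(C)C(C)(C)C)CCO[Si](C)(C)C(C)(C)C | intermediate (not isolated)
37 | (2R,3R)-2-[(2S,4S,6E)-4,6-dimethyloct-6-en-2-yl]-6-oxooxan-3-yl (2E,4E,6R)-8-[(tert-butyldimethylsilyl)oxy]-6-{[(tert-butyldimethylsilyl)oxy]methyl}-4-methylocta-2,4-dienoate | C/C=C(\C)C[C@@H](C)C[C@H](C)[C@H]1OC(=O)CC[C@H]1OC(=O)/C=C/C(C)=C/[C@H](CO[Si](C)(C)C(C)(C)C)CCO[Si](C)(C)C(C)(C)C | intermediate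
38 | (2R,3R)-2-[(2S,4S,6E)-4,6-dimethyloct-6-en-2-yl]-6-oxooxan-3-yl (2E,4E,6R)-8-hydroxy-6-(hydroxymethyl)-4-methylocta-2,4-dienoate | C/C=C(\C)C[C@@H](C)C[C@H](C)[C@H]1OC(=O)CC[C@H]1OC(=O)/C=C/C(C)=C/[C@H](CO)CCO | target

**Step count and risks**

Total: 33 steps. Longest linear sequence: 21 steps (steps 1–19, 32, 33, from ethyl tiglate); the acid arm is 12 steps (20–31) before the junction.

The three steps most likely to fail:

Step 6 (lipase hydrolysis of 7). The enzyme may show the opposite enantiotopic sense on this substrate, or acetyl migration in water may lower the ee. Fallback: set out from diol 6 and run the same enzyme class in the acylation direction in dry organic solvent (lipase from Burkholderia cepacia, vinyl acetate, i-Pr2O, rt). This acetylates the arm that hydrolysis frees and gives (2R,4E)-2-(hydroxymethyl)-4-methylhex-4-en-1-yl acetate F1; if the hydrolysis itself turns out to have the opposite sense, F1 is simply its product. A protecting-group relay then exchanges the roles of the two arms. TBDPSCl and imidazole give (2S,4E)-2-{[(tert-butyldiphenylsilyl)oxy]methyl}-4-methylhex-4-en-1-yl acetate F2. i-Bu2AlH at −78 °C gives (2S,4E)-2-{[(tert-butyldiphenylsilyl)oxy]methyl}-4-methylhex-4-en-1-ol F3. TsCl in pyridine gives (2R,4E)-2-{[(tert-butyldiphenylsilyl)oxy]methyl}-4-methylhex-4-en-1-yl 4-methylbenzenesulfonate F4. LiBHEt3 gives tert-butyl{[(2R,4E)-2,4-dimethylhex-4-en-1-yl]oxy}diphenylsilane F5. Bu4NF in THF then returns to the route at 10.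

Step 15 (alkoxyallylboration of 16). The required 4,5-syn product is the Felkin product, which a Z-allylborane disfavours intrinsically, so the reagent has to override the substrate and the diastereomer ratio may be modest. Fallback: set out from 16 and add tributyl[(2Z)-3-[(4-methoxyphenyl)methoxy]prop-2-en-1-yl]stannane with BF3·OEt2 in CH2Cl2 at −78 °C. This open-transition-state allylation gives the 3,4-syn product, and Felkin–Anh control by the α-methyl centre gives 4,5-syn, so here substrate and reagent preferences coincide. It returns to the route at 18 directly and makes no new compound (none F0).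

Step 19 (with step 32). The free cis-5-hydroxy-δ-lactone 22 can translactonise to the more stable γ-lactone before or during acylation. Fallback: set out from 21 and acylate on the open chain.
- LiBH4 in THF/MeOH opens the lactone to (4R,5R,6S,8S,10E)-4-[(4-methoxyphenyl)methoxy]-6,8,10-trimethyldodec-10-ene-1,5-diol F6.
- Et3SiOTf and 2,6-lutidine give (4R,5R,6S,8S,10E)-4-[(4-methoxyphenyl)methoxy]-6,8,10-trimethyl-1,5-bis[(triethylsilyl)oxy]dodec-10-ene F7.
- Buffered DDQ gives (4R,5R,6S,8S,10E)-6,8,10-trimethyl-1,5-bis[(triethylsilyl)oxy]dodec-10-en-4-ol F8.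
- Yamaguchi esterification with 35 gives (4R,5R,6S,8S,10E)-6,8,10-trimethyl-1,5-bis[(triethylsilyl)oxy]dodec-10-en-4-yl (2E,4E,6R)-8-[(tert-butyldimethylsilyl)oxy]-6-{[(tert-butyldimethylsilyl)oxy]methyl}-4-methylocta-2,4-dienoate F9.
- Swern conditions ((COCl)2, DMSO, Et3N) convert the primary triethylsilyl ether directly into (4R,5R,6S,8S,10E)-6,8,10-trimethyl-1-oxo-5-[(triethylsilyl)oxy]dodec-10-en-4-yl (2E,4E,6R)-8-[(tert-butyldimethylsilyl)oxy]-6-{[(tert-butyldimethylsilyl)oxy]methyl}-4-methylocta-2,4-dienoate F10.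
- Pinnick oxidation (NaClO2, NaH2PO4, 2-methylbut-2-ene) gives (4R,5R,6S,8S,10E)-4-{[(2E,4E,6R)-8-[(tert-butyldimethylsilyl)oxy]-6-{[(tert-butyldimethylsilyl)oxy]methyl}-4-methylocta-2,4-dienoyl]oxy}-6,8,10-trimethyl-5-[(triethylsilyl)oxy]dodec-10-enoic acid F11.
- HF·pyridine removes all three silyl groups to give (4R,5R,6S,8S,10E)-5-hydroxy-4-{[(2E,4E,6R)-8-hydroxy-6-(hydroxymethyl)-4-methylocta-2,4-dienoyl]oxy}-6,8,10-trimethyldodec-10-enoic acid F12.
- Acid-catalysed δ-lactonisation (pyridinium 4-methylbenzenesulfonate, CH2Cl2) returns to the route at 38.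

Further compounds
F1 | step 6 | (2R,4E)-2-(hydroxymethyl)-4-methylhex-4-en-1-yl acetate | C/C=C(\C)C[C@@H](COC(C)=O)CO
F2 | step 6 | (2S,4E)-2-{[(tert-butyldiphenylsilyl)oxy]methyl}-4-methylhex-4-en-1-yl acetate | C/C=C(\C)C[C@@H](COC(C)=O)CO[Si](c1ccccc1)(c1ccccc1)C(C)(C)C
F3 | step 6 | (2S,4E)-2-{[(tert-butyldiphenylsilyl)oxy]methyl}-4-methylhex-4-en-1-ol | C/C=C(\C)C[C@@H](CO)CO[Si](c1ccccc1)(c1ccccc1)C(C)(C)C
F4 | step 6 | (2R,4E)-2-{[(tert-butyldiphenylsilyl)oxy]methyl}-4-methylhex-4-en-1-yl 4-methylbenzenesulfonate | C/C=C(\C)C[C@@H](COS(=O)(=O)c1ccc(C)cc1)CO[Si](c1ccccc1)(c1ccccc1)C(C)(C)C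
F5 | step 6 | tert-butyl{[(2R,4E)-2,4-dimethylhex-4-en-1-yl]oxy}diphenylsilane | C/C=C(\C)C[C@@H](C)CO[Si](c1ccccc1)(c1ccccc1)C(C)(C)C
F0 | step 15 | none | none
F6 | step 19 | (4R,5R,6S,8S,10E)-4-[(4-methoxyphenyl)methoxy]-6,8,10-trimethyldodec-10-ene-1,5-diol | C/C=C(\C)C[C@@H](C)C[C@H](C)[C@@H](O)[C@@H](CCCO)OCc1ccc(OC)cc1
F7 | step 19 | (4R,5R,6S,8S,10E)-4-[(4-methoxyphenyl)methoxy]-6,8,10-trimethyl-1,5-bis[(triethylsilyl)oxy]dodec-10-ene | C/C=C(\C)C[C@@H](C)C[C@H](C)[C@@H](O[Si](CC)(CC)CC)[C@@H](CCCO[Si](CC)(CC)CC)OCc1ccc(OC)cc1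
F8 | step 19 | (4R,5R,6S,8S,10E)-6,8,10-trimethyl-1,5-bis[(triethylsilyl)oxy]dodec-10-en-4-ol | C/C=C(\C)C[C@@H](C)C[C@H](C)[C@@H](O[Si](CC)(CC)CC)[C@@H](CCCO[Si](CC)(CC)CC)O
F9 | step 19 | (4R,5R,6S,8S,10E)-6,8,10-trimethyl-1,5-bis[(triethylsilyl)oxy]dodec-10-en-4-yl (2E,4E,6R)-8-[(tert-butyldimethylsilyl)oxy]-6-{[(tert-butyldimethylsilyl)oxy]methyl}-4-methylocta-2,4-dienoate | C/C=C(\C)C[C@@H](C)C[C@H](C)[C@@H](O[Si](CC)(CC)CC)[C@@H](CCCO[Si](CC)(CC)CC)OC(=O)/C=C/C(C)=C/[C@H](CO[Si](C)(C)C(C)(C)C)CCO[Si](C)(C)C(C)(C)C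
F10 | step 19 | (4R,5R,6S,8S,10E)-6,8,10-trimethyl-1-oxo-5-[(triethylsilyl)oxy]dodec-10-en-4-yl (2E,4E,6R)-8-[(tert-butyldimethylsilyl)oxy]-6-{[(tert-butyldimethylsilyl)oxy]methyl}-4-methylocta-2,4-dienoate | C/C=C(\C)C[C@@H](C)C[C@H](C)[C@@H](O[Si](CC)(CC)CC)[C@@H](CCC=O)OC(=O)/C=C/C(C)=C/[C@H](CO[Si](C)(C)C(C)(C)C)CCO[Si](C)(C)C(C)(C)C
F11 | step 19 | (4R,5R,6S,8S,10E)-4-{[(2E,4E,6R)-8-[(tert-butyldimethylsilyl)oxy]-6-{[(tert-butyldimethylsilyl)oxy]methyl}-4-methylocta-2,4-dienoyl]oxy}-6,8,10-trimethyl-5-[(triethylsilyl)oxy]dodec-10-enoic acid | C/C=C(\C)C[C@@H](C)C[C@H](C)[C@@H](O[Si](CC)(CC)CC)[C@@H](CCC(=O)O)OC(=O)/C=C/C(C)=C/[C@H](CO[Si](C)(C)C(C)(C)C)CCO[Si](C)(C)C(C)(C)C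
F12 | step 19 | (4R,5R,6S,8S,10E)-5-hydroxy-4-{[(2E,4E,6R)-8-hydroxy-6-(hydroxymethyl)-4-methylocta-2,4-dienoyl]oxy}-6,8,10-trimethyldodec-10-enoic acid | C/C=C(\C)C[C@@H](C)C[C@H](C)[C@@H](O)[C@@H](CCC(=O)O)OC(=O)/C=C/C(C)=C/[C@H](CO)CCO
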